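The runs come from a simulation with made-up constants; scatter was added.

The amber flask was to be read at 4.2 min, so I asked what each flask does on that clock, counting target as a share of the substrate charged.

| setting | red | violet | teal | ochre | amber |
|---|---|---|---|---|---|
| substrate | 0.250 M | 0.250 M | 0.250 M | 0.380 M | 0.250 M |
| coupling partner | 0.275 M | 0.275 M | 0.410 M | 0.275 M | 0.0910 M |
| catalyst | 5.00 × 10⁻⁴ M | 0.00150 M | 5.00 × 10⁻⁴ M | 5.00 × 10⁻⁴ M | 1.60 × 10⁻⁴ M |
| time |  |  |  |  | 4.2 min |

| run | time / min | [target] / M |
|---|---|---|
| red run | 0.24 | 0.0086 |
| red run | 0.72 | 0.0191 |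
| red run | 1.4 | 0.0339 |
| red run | 2.2 | 0.0456 |
| red run | 3.1 | 0.0539 |
| red run | 4.2 | 0.0592 |
| violet run | 0.24 | 0.0225 |
| violet run | 0.72 | 0.0595 |
| violet run | 1.4 | 0.0907 |
| violet run | 2.2 | 0.1102 |
| violet run | 3.1 | 0.1102 |
| violet run | 4.2 | 0.0991 |
| teal run | 0.24 | 0.0085 |
| teal run | 0.72 | 0.0247 |
| teal run | 1.4 | 0.0416 |
| teal run | 2.2 | 0.0571 |
| teal run | 3.1 | 0.0651 |
| teal run | 4.2 | 0.0719 |
| ochre run | 0.24 | 0.0086 |
| ochre run | 0.72 | 0.0215 |
| ochre run | 1.4 | 0.0348 |
| ochre run | 2.2 | 0.0494 |
| ochre run | 3.1 | 0.0571 |
| ochre run | 4.2 | 0.0631 |

(readings scatter by 8 × 10⁻⁴ M)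

1. how the opening rate goes with [coupling partner] round the charge of the red run: the exponent of the rate at two percent of substrate gone to target
2. how the opening rate goes with [catalyst] round the charge of the red run: the exponent of the rate at two percent of substrate gone to target
3. target in the amber run at 4.2 min, as a share of the substrate charged

- Overall: substrate + coupling partner -> target, with catalyst as catalyst.
- Constant volume, constant temperature.
- What is held in complexes is read along with the free species.
- An order is taken over about fifteen percent of the charge, up and down.

My ladder used the fill time: the substrate charge divided by the mean rate up to 1.4 min. In the violet flask it was 3.86 min, shorter than the reading time, and the violet readings of target fell from 44.1% at 3.1 min to 39.6% at 4.2 min. That net fall reads as a time of 10.4 min. The red fill time was 10.3 min, longer than the reading time, and red stood at 23.7% when read.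

I assumed that loss runs on the clock, so I compared amber with red at the same time and worked in decades. The partner slope, decades of target per decade of coupling partner at fixed clock time, is 0.512, from teal over red at 1.4 min. Violet over red gave the catalyst slope in the same way:

catalyst slope = 0.896

amber below red = 0.512 × −0.480 + 0.896 × −0.495 = −0.689 decades

amber share = 4.84%

This walks the partner slope well beyond the step it was read over. The amber fill time comes to 50.5 min, the top rung, longer than the others. The coupling partner is amber's limiting reagent, charged below the substrate, and the target standing at my share equals 13.3% of the partner charge.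

The forecast gave 0.58, 0.95 and 5.3%, a higher amber share than mine: “Allowing for partner depletion and target loss gives about 0.013 M, or roughly 5%.”

    catalyst + substrate ⇌ catalyst-substrate complex, settled at all times (21.20 M⁻¹)
    catalyst-substrate complex + coupling partner ⇌ ternary complex, settled at all times (4.110 M⁻¹)
    ternary complex → target + catalyst (273.6 min⁻¹)
    2 coupling partner ⇌ idle reagent dimer, settled at all times (11.40 M⁻¹)
    target → decomposed product (0.3408 min⁻¹)

The flask gave 0.49, 1.1 and 4.71%, with the partner order below the forecast's 0.58. At 4.2 min, amber stood −0.701 decades from the red reading. Of my −0.689 decades, the partner slope had supplied −0.246. On the teal flask, the same slope lifts red's rate at the two-percent point, 0.122 min⁻¹ of the substrate charge, to 0.149 min⁻¹, and the teal rate stored for that point is 0.147 min⁻¹.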